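## Retrosynthetic overview

1. Target ⇒ tricyclic chromanone–δ-lactone phenol + prenyl donor. The last operation opens the lactone (freeing the acid and the C5 enol) and dearomatises ring A by C8-prenylation, the final event assumed in the plant.
2. Ring B (chromanone) ⇒ 7-hydroxy-8-tigloyl-dihydrocoumarin by quinine-catalysed oxa-Michael closure (sets C2/C3 cis). The lactone ties up the other ortho oxygen, so only the required regioisomer can close.
3. Ring C (temporary δ-lactone, propyl stereocentre) ⇒ 2-lavandulylphloroglucinol + (E)-hex-2-enal via a carbene-bound unsaturated acyl azolium, a thioester mimic of enoyl-CoA conjugate addition/lactonisation.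
4. 2-Lavandulylphloroglucinol ⇒ MOM-protected phloroglucinol aryllithium + (S)-lavandulyl triflate; (S)-lavandulol ⇐ Evans dienolate prenylation.
5. Ring order: ring A bought (phloroglucinol) → lactone ring C → chromanone ring B → ring C opened and ring A dearomatised.

Assumption: (S)-lavandulol is not a cheap catalogue item and is therefore made; the hand of each chiral catalyst (steps 7, 9, 10) is taken from the closest precedent and would be confirmed on the first run, the opposite hand being on sale in each case (quinidine for quinine).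

Lavandulyl = 5-methyl-2-(prop-1-en-2-yl)hex-4-en-1-yl. Compounds 17–20 use coumarin numbering; 21–24 use chroman-4-one numbering.

## Route

Step 1
Reactants: 1 (S)-4-benzyl-1,3-oxazolidin-2-one; 2 3-methylbut-2-enoyl chloride
Product: 4 (S)-4-benzyl-3-(3-methylbut-2-enoyl)-1,3-oxazolidin-2-one, via lithium oxazolidinide 3 (not isolated)
Conditions: n-BuLi, THF, −78 °C; then 2, −78 → 0 °C
Reagents that add atoms: none
Why: N-acylation of the lithiated auxiliary by the acid chloride; no new stereocentre.

Step 2
Reactants: 4 (S)-4-benzyl-3-(3-methylbut-2-enoyl)-1,3-oxazolidin-2-one; 5 prenyl bromide (1-bromo-3-methylbut-2-ene)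
Product: 7 (4S)-4-benzyl-3-[(2S)-5-methyl-2-(prop-1-en-2-yl)hex-4-enoyl]-1,3-oxazolidin-2-one, via sodium (Z)-dienolate 6 (not isolated)
Conditions: NaN(SiMe3)2, THF, −78 °C; then 5, −78 → −40 °C
Reagents that add atoms: none
Why: Evans asymmetric alkylation in its deconjugative form: γ-deprotonation gives the chelated (Z)-dienolate, which is prenylated at Cα on the face opposite the benzyl group, setting the lavandulyl stereocentre (2S).

Step 3
Reactants: 7 (4S)-4-benzyl-3-[(2S)-5-methyl-2-(prop-1-en-2-yl)hex-4-enoyl]-1,3-oxazolidin-2-one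
Product: 8 (S)-lavandulol [(2S)-5-methyl-2-(prop-1-en-2-yl)hex-4-en-1-ol]
Conditions: LiBH4, THF, 0 → 25 °C
Reagents that add atoms: none
Why: Hydride reduction of the exocyclic imide carbonyl releases the primary alcohol and the recoverable auxiliary; the non-basic conditions leave the allylic α-centre untouched.

Step 4
Reactants: 9 phloroglucinol (benzene-1,3,5-triol)
Product: 10 1,3,5-tris(methoxymethoxy)benzene
Conditions: MOMCl, iPr2NEt, CH2Cl2, 0 → 25 °C
Reagents that add atoms: chloromethyl methyl ether (MOMCl), COCCl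
Why: Threefold O-alkylation (acetal formation) gives a symmetric arene whose ring C–H bonds each lie between two ortho-directing groups.

Step 5
Reactants: 8 (S)-lavandulol; 10 1,3,5-tris(methoxymethoxy)benzene
Product: 14 2-[(2R)-lavandulyl]-1,3,5-tris(methoxymethoxy)benzene, via lithium (S)-lavandulolate 11 (not isolated), via (S)-lavandulyl triflate 12 (not isolated), via 2,4,6-tris(methoxymethoxy)phenyllithium 13 (not isolated)
Conditions: flask A: 8, n-BuLi, Et2O, −78 °C, then Tf2O, −78 °C; flask B: 10 (1.5 equiv), n-BuLi, THF, 0 °C; A into B, −78 → −20 °C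
Reagents that add atoms: none
Why: Directed ortho-lithiation followed by SN2 alkylation with a primary triflate, chosen because it outruns E2 loss to the conjugated diene that a halide would suffer. The stereocentre is β to the reacting carbon and is not touched; its descriptor changes from S to R only by CIP priority.

Step 6
Reactants: 14 2-[(2R)-lavandulyl]-1,3,5-tris(methoxymethoxy)benzene
Product: 15 2-[(2R)-lavandulyl]benzene-1,3,5-triol
Conditions: HCl (1.25 M in MeOH), 25 °C
Reagents that add atoms: none
Why: Acid-catalysed acetal methanolysis; dilute acid at room temperature is kept below the threshold for cyclisation of the isopropenyl group onto the ortho phenols.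

Step 7
Reactants: 15 2-[(2R)-lavandulyl]benzene-1,3,5-triol; 16 (E)-hex-2-enal
Product: 17 (4R)-5,7-dihydroxy-6-[(2R)-lavandulyl]-4-propyl-3,4-dihydro-2H-chromen-2-one
Conditions: (5aS,10bR)-2-mesityl-5a,10b-dihydro-4H,6H-indeno[2,1-b][1,2,4]triazolo[4,3-d][1,4]oxazin-2-ium tetrafluoroborate (10 mol%), K2CO3 (20 mol%), 3,3',5,5'-tetra-tert-butyldiphenoquinone (1.1 equiv), toluene, 25 °C
Reagents that add atoms: none
Why: Oxidative N-heterocyclic carbene catalysis turns the enal into an α,β-unsaturated acyl azolium; a free ring carbon (the two are equivalent by side-chain rotation) adds to the β-carbon on the face left open by the aminoindanol backbone, setting the propyl centre (4R). The acyl azolium is then expected to be captured by the least hindered hydroxyl, the one para to lavandulyl, giving the lactone that later forces the chromanone regiochemistry.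

Step 8
Reactants: 17 (4R)-5,7-dihydroxy-6-[(2R)-lavandulyl]-4-propyl-3,4-dihydro-2H-chromen-2-one; 18 tigloyl chloride [(E)-2-methylbut-2-enoyl chloride]
Product: 20 (4R)-5,7-dihydroxy-6-[(2R)-lavandulyl]-8-[(2E)-2-methylbut-2-enoyl]-4-propyl-3,4-dihydro-2H-chromen-2-one, via bis(bromomagnesium) phenoxide 19 (not isolated)
Conditions: EtMgBr (2.05 equiv), Et2O/toluene, −20 → 0 °C; then 18 (1.1 equiv), toluene, 25 °C; aq. NH4Cl
Reagents that add atoms: none
Why: Metal-template ortho C-acylation of a bromomagnesium phenoxide with an unsaturated acyl chloride (Friedel–Crafts type without protic or strong Lewis acid), so the lavandulyl alkenes survive; C8 is the only free ring position and no stereocentre is formed.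

Step 9
Reactants: 20 (4R)-5,7-dihydroxy-6-[(2R)-lavandulyl]-8-[(2E)-2-methylbut-2-enoyl]-4-propyl-3,4-dihydro-2H-chromen-2-one
Product: 21 tricyclic chromanone lactone: (2R,3S)-7-hydroxy-2,3-dimethyl-8-[(2R)-lavandulyl]chroman-4-one whose O5 and C6 are bridged by C(=O)–CH2–(R)-CH(n-Pr)
Conditions: (−)-quinine (20 mol%), chlorobenzene, 25 °C
Reagents that add atoms: none
Why: Quinine-catalysed intramolecular 6-endo oxa-Michael addition of the only hydroxyl ortho to the tigloyl group (the other ortho oxygen is the lactone oxygen). The alkaloid controls the face of O–C bond formation and the protonation, giving the cis-(2R,3S) chromanone as with 7-hydroxy-8-tigloylcoumarins.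

Step 10
Reactants: 21 tricyclic chromanone lactone; 22 prenyl acetate (3-methylbut-2-en-1-yl acetate)
Product: 24 (3R)-3-[(2R,3S,8R)-5-hydroxy-2,3-dimethyl-8-(3-methylbut-2-en-1-yl)-8-[(2R)-5-methyl-2-(prop-1-en-2-yl)hex-4-en-1-yl]-4,7-dioxo-3,4,7,8-tetrahydro-2H-chromen-6-yl]hexanoic acid, via trilithium seco-acid salt 23 (not isolated)
Conditions: LiOH·H2O (3.1 equiv), THF/H2O 3:1, 0 °C; then Pd2(dba)3·CHCl3 (2.5 mol%), (R,R)-DACH-phenyl Trost ligand (7.5 mol%), 22 (1.2 equiv), 0 → 25 °C; cold dilute HCl to pH 3–4
Reagents that add atoms: water, O (supplied as LiOH·H2O)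
Why: Proposed new method: hydroxide opens the aryl lactone to the carboxylate–diphenoxide 23; a zerovalent palladium–Trost ligand complex ionises prenyl acetate to a chiral π-prenyl cation that is attacked at its unsubstituted terminus by C8, the ring carbon between the ether oxygen and the C7 phenoxide and the less hindered of the two alkylated ring carbons, dearomatising ring A to the stable vinylogous-acid enolate of 24 (O-prenyl ethers and the prenyl ester re-ionise under the catalyst and funnel to carbon); the ligand pocket, not the remote substrate centres, must choose the ring face and so set C8 (R); closest known reaction types are the base-mediated dearomative C-prenylation of di-C-alkylated acylphloroglucinols (lupulone type) and the palladium-catalysed Tsuji–Trost asymmetric linear prenylation of oxindoles and allylic dearomatisation of naphthols.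

## Compound list

1 | (S)-4-benzyl-1,3-oxazolidin-2-one | O=C1N[C@@H](Cc2ccccc2)CO1 | starting material
2 | 3-methylbut-2-enoyl chloride | CC(C)=CC(=O)Cl | starting material
3 | lithium (S)-4-benzyl-2-oxo-1,3-oxazolidin-3-ide | [Li]N1[C@@H](Cc2ccccc2)COC1=O | intermediate (not isolated)
4 | (S)-4-benzyl-3-(3-methylbut-2-enoyl)-1,3-oxazolidin-2-one | CC(C)=CC(=O)N1[C@@H](Cc2ccccc2)COC1=O | intermediate
5 | prenyl bromide | CC(C)=CCBr | starting material
6 | sodium (Z)-dienolate of 4 | C=C(C)/C=C(\O[Na])N1[C@@H](Cc2ccccc2)COC1=O | intermediate (not isolated)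
7 | (4S)-4-benzyl-3-[(2S)-5-methyl-2-(prop-1-en-2-yl)hex-4-enoyl]-1,3-oxazolidin-2-one | C=C(C)[C@H](CC=C(C)C)C(=O)N1[C@@H](Cc2ccccc2)COC1=O | intermediate
8 | (S)-lavandulol | C=C(C)[C@H](CC=C(C)C)CO | intermediate
9 | phloroglucinol | Oc1cc(O)cc(O)c1 | starting material
10 | 1,3,5-tris(methoxymethoxy)benzene | COCOc1cc(OCOC)cc(OCOC)c1 | intermediate
11 | lithium (S)-lavandulolate | C=C(C)[C@H](CC=C(C)C)CO[Li] | intermediate (not isolated)
12 | (S)-lavandulyl trifluoromethanesulfonate | C=C(C)[C@H](CC=C(C)C)COS(=O)(=O)C(F)(F)F | intermediate (not isolated)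
13 | 2,4,6-tris(methoxymethoxy)phenyllithium | [Li]c1c(OCOC)cc(OCOC)cc1OCOC | intermediate (not isolated)
14 | 2-[(2R)-lavandulyl]-1,3,5-tris(methoxymethoxy)benzene | C=C(C)[C@H](CC=C(C)C)Cc1c(OCOC)cc(OCOC)cc1OCOC | intermediate
15 | 2-[(2R)-lavandulyl]benzene-1,3,5-triol | C=C(C)[C@H](CC=C(C)C)Cc1c(O)cc(O)cc1O | intermediate
16 | (E)-hex-2-enal | CCC/C=C/C=O | starting material
17 | (4R)-5,7-dihydroxy-6-[(2R)-lavandulyl]-4-propyl-3,4-dihydro-2H-chromen-2-one | C=C(C)[C@H](CC=C(C)C)Cc1c(O)cc2OC(=O)C[C@@H](CCC)c2c1O | intermediate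
18 | tigloyl chloride | C/C=C(\C)C(=O)Cl | starting material
19 | bis(bromomagnesium) phenoxide of 17 | C=C(C)[C@H](CC=C(C)C)Cc1c(O[Mg]Br)cc2OC(=O)C[C@@H](CCC)c2c1O[Mg]Br | intermediate (not isolated)
20 | (4R)-5,7-dihydroxy-6-[(2R)-lavandulyl]-8-[(2E)-2-methylbut-2-enoyl]-4-propyl-3,4-dihydro-2H-chromen-2-one | C=C(C)[C@H](CC=C(C)C)Cc1c(O)c(C(=O)/C(C)=C/C)c2OC(=O)C[C@@H](CCC)c2c1O | intermediate
21 | (2R,3S)-7-hydroxy-2,3-dimethyl-8-[(2R)-lavandulyl]chroman-4-one bridged O5 to C6 by C(=O)–CH2–(R)-CH(n-Pr) | C=C(C)[C@H](CC=C(C)C)Cc1c(O)c2c(OC(=O)C[C@H]2CCC)c3c1O[C@H](C)[C@H](C)C3=O | intermediate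
22 | prenyl acetate | CC(=O)OCC=C(C)C | starting material
23 | trilithium salt of (3R)-3-[(2R,3S)-5,7-dihydroxy-2,3-dimethyl-8-[(2R)-lavandulyl]-4-oxochroman-6-yl]hexanoic acid | C=C(C)[C@H](CC=C(C)C)Cc1c(O[Li])c([C@H](CCC)CC(=O)O[Li])c(O[Li])c2c1O[C@H](C)[C@H](C)C2=O | intermediate (not isolated)
24 | (3R)-3-[(2R,3S,8R)-5-hydroxy-2,3-dimethyl-8-(3-methylbut-2-en-1-yl)-8-[(2R)-lavandulyl]-4,7-dioxo-3,4,7,8-tetrahydro-2H-chromen-6-yl]hexanoic acid | C=C(C)[C@H](CC=C(C)C)C[C@@]1(CC=C(C)C)C(=O)C([C@H](CCC)CC(=O)O)=C(O)C2=C1O[C@H](C)[C@H](C)C2=O | target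

## Count and risks

Total step count: 10. Longest linear sequence: 9 (steps 1, 2, 3, 5, 6, 7, 8, 9, 10).

Three steps most likely to fail:

Step 10 (face selectivity at C8; also C8 versus C6 and C versus O alkylation). The fallback sets out from 21 and comes back at 24. The single free hydroxyl of 21 is converted with tert-butyl 2-methylbut-3-en-2-yl carbonate and Pd(PPh3)4 into the 7-O-(2-methylbut-3-en-2-yl) ether F1. Warming F1 with Eu(fod)3 in toluene drives an aromatic Claisen rearrangement onto the blocked ortho carbon C8 and gives the neutral dearomatised dienone lactone F2. Face control is not expected, but the two C8 epimers are ordinary diastereomers and can be separated by chromatography. Brief LiOH treatment of the 8R epimer opens its vinylogous-anhydride lactone to 24.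

Step 7 (lactone closing on the hydroxyl next to lavandulyl, double annulation, oxidation of the triol, enantioselectivity). The fallback sets out from 15 (with 16) and comes back at 17. Iminium catalysis with (S)-α,α-diphenylprolinol trimethylsilyl ether and benzoic acid effects a Friedel–Crafts-type conjugate addition; the ring carbon adds anti to the diarylsilyloxymethyl group (4R). The adduct closes to the lactol (4R)-6-[(2R)-lavandulyl]-4-propylchromane-2,5,7-triol F3, which equilibrates through its open aldehyde toward the less hindered oxygen. Oxidation of F3 with Ag2CO3 on Celite gives 17.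

Step 8 (O- instead of C-acylation, or premature racemic ring closure on magnesium). The fallback sets out from 17 and comes back at 20. The less hindered C7 hydroxyl is esterified with 18 and Et3N at −40 °C to the 7-O-tiglate ester F4. A photo-Fries rearrangement (254 nm, benzene) then moves the acyl group to the only free ortho carbon, C8, to give 20.

Further compounds
F1 | step 10 | 7-O-(2-methylbut-3-en-2-yl) ether of 21 | C=C(C)[C@H](CC=C(C)C)Cc1c(OC(C)(C)C=C)c2c(OC(=O)C[C@H]2CCC)c3c1O[C@H](C)[C@H](C)C3=O
F2 | step 10 | (8R)-8-prenyl-8-[(2R)-lavandulyl]-7-oxo dienone of 21 with the O5–C6 lactone intact | C=C(C)[C@H](CC=C(C)C)C[C@@]1(CC=C(C)C)C(=O)C2=C(OC(=O)C[C@H]2CCC)C3=C1O[C@H](C)[C@H](C)C3=O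
F3 | step 7 | (4R)-6-[(2R)-lavandulyl]-4-propylchromane-2,5,7-triol (lactol, anomer mixture) | C=C(C)[C@H](CC=C(C)C)Cc1c(O)cc2OC(O)C[C@@H](CCC)c2c1O
F4 | step 8 | (4R)-5-hydroxy-6-[(2R)-lavandulyl]-2-oxo-4-propylchroman-7-yl (E)-2-methylbut-2-enoate | C=C(C)[C@H](CC=C(C)C)Cc1c(OC(=O)/C(C)=C/C)cc2OC(=O)C[C@@H](CCC)c2c1O
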